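The numbers in the tables are simulated on assumed constants, and the scatter is random.

Decide at the outset to carry one dimensionless number for the flask, not a fitted model, and to build it from the theta and eta runs.

common to all: starting material 0.11 M; precatalyst 0.006 mol%

| run | second substrate | remark | time |
|---|---|---|---|
| theta | 1.8 equiv (in portions, 3) | run made earlier; portions every 2.5 min |  |
| eta | 2.9 equiv (in portions, 3) | run made earlier; portions every 2.5 min |  |
| flask | 1.30 equiv (in portions, 3) | the portions of second substrate follow each other after 2.5 min, the first at the start | 20 min |

| run | time / min | ternary complex / % | product / % | starting material / % | starting complex / % |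
|---|---|---|---|---|---|
| theta | 2.00 | 0 | 0.2 | 100.0 | 0.8 |
| theta | 6.00 | 0.2 | 2.4 | 98.0 | 0 |
| theta | 10.0 | 0.3 | 8.4 | 92.3 | 0 |
| theta | 15.0 | 0.2 | 19.0 | 80.7 | 0 |
| eta | 1.33 | 0.4 | 0 | 100.3 | 0 |
| eta | 3.00 | 0.1 | 0.3 | 99.0 | 0.1 |
| eta | 6.00 | 0.2 | 3.4 | 96.3 | 0.1 |
| eta | 15.0 | 0 | 30.4 | 69.1 | 0 |

(each reading ± 0.3 percentage points)



1. the species that holds most of what was charged as starting material, at 20 min (ternary complex / starting complex / starting material / product)
2. the largest share itself, whichever of these holds it, in percent of the starting material charged

1. In the theta run, after the last portion, product climbs from 8.4% at 10.0 min to 19.0% at 15.0 min, which reads as a power of time with exponent 2.01; you take this as product growing with the square of time, a rate that rises with time.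

2. At 15.0 min the eta run holds 1.60 times the theta product, against a charge ratio of 1.61, so you read product as proportional to the second substrate charged.

3. Multiply the theta product at 15.0 min by the charge ratio, the squared time ratio and the loading ratio (untested by these runs, and 1.00 here). This gives the conversion number, the fraction of the limiting reagent, starting material, turned into product: 24.4% for the flask. Starting material should therefore hold most, at 75.6%.

4. To test the charge scaling at an earlier time, scale the theta product at 6.00 min to the eta charge: you get 3.87% against 3.4% read, a gap of 0.47 percentage points beside a scatter of 0.3 points. The square of time fares worse early, since from the theta product at 15.0 min it gives 3.04% at 6.00 min against 2.4% read, so you hold it as a rule for late times. You commit to the one number knowing that it reaches beyond the runs, to a later time and a smaller charge of second substrate.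

The forecast says starting material at 77%, a share above yours, holding that "The rate is therefore about first order in second substrate".

The flask gives starting material at 75.7%, with 24.3% of product against the conversion number of 24.4%.

    starting material + enzyme ⇌ starting complex (K = 9.70 M⁻¹, k = 4.90 × 10⁵ M⁻¹ min⁻¹)
    second substrate + starting complex ⇌ ternary complex (K = 57.0 M⁻¹, k = 4.20 × 10⁵ M⁻¹ min⁻¹)
    ternary complex → enzyme + product (k = 1400 min⁻¹)
    enzyme → spent catalyst (k = 0.00560 min⁻¹)
    second substrate + precatalyst → enzyme + spent reagent (k = 0.220 M⁻¹ min⁻¹)

Now take a neighbouring flask, the same recipe with 0.0015 mol% of precatalyst. Its loading ratio of 0.250 brings the conversion number down to 6.10%. That flask ends with 6.41% of product and 93.6% of its starting material left.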